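## Retrosynthetic overview

The aryl ester C–O bond between the ring A carbonyl and O-4 of ring B is cut first. This gives everninic acid (ring A, bought) and benzyl 2,4-dihydroxy-6-pentylbenzoate, whose benzyl ester is removed by hydrogenolysis in the last step.
The plan rests on ring B. Its carbons C1–C6, the carboxyl carbon on C1 and the pentyl chain on C6 form one unbranched C12 chain oxygenated on every second carbon (carboxyl, C2–OH, C4–OH, C6 as a former ketone). This is a folded 3,5,7-trioxododecanoate, and the C1–C6 ring bond is its C2–C7 aldol bond.
The unstable triketone is carried as a 4-pyranone ring, in which C2, C4 and C6 hold chain C3, C5 and C7 at the right oxidation level, so methyl 2-(4-oxo-6-pentyl-4H-pyran-2-yl)acetate is an isomer of methyl 2,4-dihydroxy-6-pentylbenzoate.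
Both side chains of this pyranone are cut at their lateral carbons, which leads back to 2,6-dimethyl-4H-pyran-4-one, 1-iodobutane and dimethyl carbonate.
Ring order: the pyranone ring is bought, ring B is made from it in the key step, and ring A is bought and joined last.

Key step: step 3

Remark: the target has no stereocentre and no configured double bond, so no step has to set configuration. The geometry of the transient open-chain enol ether does not matter, because its C7 ends as an arene carbon.

## Route

Step 1
Reactants: 1 2,6-dimethyl-4H-pyran-4-one; 2 1-iodobutane
Product: 4 2-methyl-6-pentyl-4H-pyran-4-one, via lithium 2-methyl-6-methylidene-6H-pyran-4-olate 3 (not isolated)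
Conditions: LiN(iPr)2 (1.05 equiv), THF, −78 °C; then n-BuI (1.2 equiv), DMPU, −78 → 0 °C
Reagents that add atoms: 1-iodobutane (2), CCCCI
Why: Lateral (vinylogous) deprotonation of a 4-pyranone methyl group gives the cross-conjugated dienolate 3, which the primary iodide alkylates at its exocyclic carbon in an SN2 enolate alkylation that restores the pyranone; the two methyl groups of 1 are equivalent, so only the extent of alkylation has to be held by the amount of base.

Step 2
Reactants: 4 2-methyl-6-pentyl-4H-pyran-4-one; 5 dimethyl carbonate
Product: 7 methyl 2-(4-oxo-6-pentyl-4H-pyran-2-yl)acetate, via lithium 2-methylidene-6-pentyl-2H-pyran-4-olate 6 (not isolated)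
Conditions: LiN(SiMe3)2 (2.2 equiv), THF, −78 °C; then (MeO)2CO (1.5 equiv), −78 → 0 °C; cold 1 M HCl quench
Reagents that add atoms: dimethyl carbonate (5), COC(=O)OC
Why: This is a crossed Claisen-type C-acylation of a lateral dienolate by a carbonate, in which the bulky amide takes the proton from the unhindered CH3 rather than from the pentyl α-CH2, and a second equivalent of base is required because the new CH2 is far more acidic than 4, so the product is deprotonated as it forms, which drives the reversible acylation forward and blocks a second acylation.

Step 3
Reactants: 7 methyl 2-(4-oxo-6-pentyl-4H-pyran-2-yl)acetate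
Product: 9 methyl 2,4-dihydroxy-6-pentylbenzoate, via methyl 7-methoxy-3,5-dioxododec-6-enoate 8 (not isolated)
Conditions: Mg(OMe)2 (3 equiv), dry MeOH, reflux, Ar; then cold 1 M HCl
Reagents that add atoms: none
Why: The alkoxide first deprotonates the side-chain CH2, which removes pyranone C2 from play as an acceptor, so methoxide adds in conjugate fashion at C6, the carbon that bears the pentyl group, and cleavage of the C6–O1 bond releases 8, the C7 methyl enol ether of methyl 3,5,7-trioxododecanoate, directly as its C2/C4 dianion bound to divalent magnesium. C2 is not the most acidic carbon of such a chain (a methylene between two ketones is), so its use as the donor depends on this double ionisation, in which the less stabilised C2 centre is the more nucleophilic one; after rotation about C3–C4 it attacks C7 and forms the C2–C7 bond, which is the C1–C6 bond of ring B. Ring B closes by addition–elimination at the β-methoxy enone, a 6-endo-trig closure (should C7 react as a free ketone, a 6-exo-trig aldol whose enolate is enolexo towards the ester and enolendo towards C3, both allowed), and loss of methanol followed by enolisation at C3 and C5 gives the arene irreversibly, so that 7 and 9 are isomers and methanol is only borrowed. The closest known reactions are the alkali opening of 2,6-dialkyl-4-pyranones to 1,3,5-triketones and the mild-base aldol aromatisation of 3,5,7-triketo esters to orsellinate-type resorcylates. The step needs the C2-to-C7 mode to beat Claisen closure (C6 onto the ester carbon C1), the C8-to-C3 aldol and lactonisation of the C5 enol onto C1: as long as C7 is an enol ether, C6 is a vinylic CH that cannot serve as Claisen donor and no 5,7-diketonate is on offer to magnesium, whose chelate across the C1 and C3 oxygens already has the shape of the salicylate product; C8 is far less acidic than C2; and a 2-pyranone would be reopened by methoxide whereas aromatisation is not reversed. No stereocentre is formed.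

Step 4
Reactants: 9 methyl 2,4-dihydroxy-6-pentylbenzoate
Product: 10 2,4-dihydroxy-6-pentylbenzoic acid (olivetolic acid)
Conditions: KOH (8 equiv), DMSO–H2O (3:1), 40 °C, Ar; then 1 M HCl, 0 °C, to pH 2, extraction and evaporation below 30 °C
Reagents that add atoms: potassium hydroxide, [K+].[OH-]
Why: This is a BAc2 saponification of a hindered, hydrogen-bonded salicylate-type ester, speeded by poorly solvated hydroxide in aqueous DMSO, in which the product stays in the flask as its salt, which should hold its CO2 at this temperature, and the free β-resorcylic acid is released only in the cold.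

Step 5
Reactants: 10 2,4-dihydroxy-6-pentylbenzoic acid
Product: 12 benzyl 2,4-dihydroxy-6-pentylbenzoate, via potassium 2,4-dihydroxy-6-pentylbenzoate 11 (not isolated)
Conditions: KHCO3 (1.1 equiv), BnBr (1.05 equiv), DMF, rt
Reagents that add atoms: benzyl bromide, BrCc1ccccc1
Why: This is an SN2 O-alkylation of a carboxylate, in which hydrogencarbonate ionises the carboxylic acid but not the phenols, so benzyl bromide meets carboxylate 11 as the only anionic nucleophile.

Step 6
Reactants: 12 benzyl 2,4-dihydroxy-6-pentylbenzoate; 13 everninic acid (2-hydroxy-4-methoxy-6-methylbenzoic acid)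
Product: 15 benzyl 2-hydroxy-4-[(2-hydroxy-4-methoxy-6-methylbenzoyl)oxy]-6-pentylbenzoate, via 2-hydroxy-4-methoxy-6-methylbenzoic trifluoroacetic anhydride 14 (not isolated)
Conditions: (CF3CO)2O (5 equiv), toluene, 0 °C → rt; evaporation, aq. NaHCO3 wash
Reagents that add atoms: everninic acid (13), COc1cc(C)c(C(=O)O)c(O)c1
Why: This is the mixed-anhydride esterification established for lichen depsides, in which trifluoroacetic anhydride turns 13 into the aroyl trifluoroacetate 14, whose electron-rich aroyl group passes to the free and more acidic 4-OH of 12, while the 2-OH groups of both partners are tied up in hydrogen bonds to their ortho carbonyl groups and shielded by them.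

Step 7
Reactants: 15 benzyl 2-hydroxy-4-[(2-hydroxy-4-methoxy-6-methylbenzoyl)oxy]-6-pentylbenzoate
Product: 16 2-hydroxy-4-[(2-hydroxy-4-methoxy-6-methylbenzoyl)oxy]-6-pentylbenzoic acid (target)
Conditions: H2 (1 atm), 10% Pd/C, EtOAc, rt
Reagents that add atoms: none
Why: Catalytic hydrogenolysis of the benzylic C–O bond under neutral conditions frees the acid without touching the aryl ester link, the phenols or the methyl ether, and avoids the base or heat that would cleave the depside or cost CO2.

## Compound list

1 | 2,6-dimethyl-4H-pyran-4-one | Cc1cc(=O)cc(C)o1 | starting material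
2 | 1-iodobutane | CCCCI | starting material
3 | lithium 2-methyl-6-methylidene-6H-pyran-4-olate (not isolated) | [Li+].[O-]C1=CC(=C)OC(C)=C1 | intermediate
4 | 2-methyl-6-pentyl-4H-pyran-4-one | CCCCCc1cc(=O)cc(C)o1 | intermediate
5 | dimethyl carbonate | COC(=O)OC | starting material
6 | lithium 2-methylidene-6-pentyl-2H-pyran-4-olate (not isolated) | [Li+].[O-]C1=CC(=C)OC(CCCCC)=C1 | intermediate
7 | methyl 2-(4-oxo-6-pentyl-4H-pyran-2-yl)acetate | CCCCCc1cc(=O)cc(CC(=O)OC)o1 | intermediate
8 | methyl 7-methoxy-3,5-dioxododec-6-enoate, the C7 methyl enol ether of methyl 3,5,7-trioxododecanoate (present as magnesium chelate, double-bond geometry not fixed, not isolated) | CCCCCC(OC)=CC(=O)CC(=O)CC(=O)OC | intermediate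
9 | methyl 2,4-dihydroxy-6-pentylbenzoate | CCCCCc1cc(O)cc(O)c1C(=O)OC | intermediate
10 | 2,4-dihydroxy-6-pentylbenzoic acid (olivetolic acid) | CCCCCc1cc(O)cc(O)c1C(=O)O | intermediate
11 | potassium 2,4-dihydroxy-6-pentylbenzoate (not isolated) | CCCCCc1cc(O)cc(O)c1C(=O)[O-].[K+] | intermediate
12 | benzyl 2,4-dihydroxy-6-pentylbenzoate | CCCCCc1cc(O)cc(O)c1C(=O)OCc1ccccc1 | intermediate
13 | everninic acid (2-hydroxy-4-methoxy-6-methylbenzoic acid) | COc1cc(C)c(C(=O)O)c(O)c1 | starting material
14 | 2-hydroxy-4-methoxy-6-methylbenzoic trifluoroacetic anhydride (not isolated) | COc1cc(C)c(C(=O)OC(=O)C(F)(F)F)c(O)c1 | intermediate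
15 | benzyl 2-hydroxy-4-[(2-hydroxy-4-methoxy-6-methylbenzoyl)oxy]-6-pentylbenzoate | CCCCCc1cc(OC(=O)c2c(C)cc(OC)cc2O)cc(O)c1C(=O)OCc1ccccc1 | intermediate
16 | 2-hydroxy-4-[(2-hydroxy-4-methoxy-6-methylbenzoyl)oxy]-6-pentylbenzoic acid | CCCCCc1cc(OC(=O)c2c(C)cc(OC)cc2O)cc(O)c1C(=O)O | target

## Step count

Total step count: 7.
Longest linear sequence: 7 steps (1 → 4 → 7 → 9 → 10 → 12 → 15 → 16).

## Steps most likely to fail

**Step 3 (key step).**
- Conjugate addition to the deprotonated, electron-rich pyranone may be slow.
- Adventitious water may hydrolyse the C7 enol ether. The terminal diketone can then bind magnesium and the chain can fold for Claisen closure, so magnesium alone is no safeguard for the aldol mode.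
- Methoxide may enter at C2 instead of C6, which would carry a methyl ether into the arene.

Fallback: the order of carboxylation and ring opening is reversed, and the closure is run on the free acid. It sets out from 4. Warm aqueous Ba(OH)2 opens the pyranone, and cold dilute acid gives undecane-2,4,6-trione F1. Threefold deprotonation with LiN(iPr)2 (3.3 equiv, THF, 0 °C) follows. Carboxylation with CO2 at the terminal carbanion derived from the methyl group then gives 3,5,7-trioxododecanoic acid F2. In aqueous acetate buffer at pH 5 this acid undergoes the same C2-to-C7 aldol aromatisation. As a carboxylate it has no leaving group for Claisen closure. The fallback comes back to the route at 10 and makes steps 2 to 4 unnecessary.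

**Step 2.**
- Proton removal from the pentyl α-CH2 may compete with removal from the methyl group.
- Acylation by the carbonate may be sluggish at low temperature, which leaves time for the dienolate to add to pyranone that has not yet been deprotonated.
- Acylation may occur on oxygen.

Fallback: the two lateral functionalisations change places, so that the acylation needs no site selection. It sets out from 1. LiN(SiMe3)2 (2.2 equiv) and dimethyl carbonate 5 give methyl 2-(6-methyl-4-oxo-4H-pyran-2-yl)acetate F3, and either methyl group leads to the same compound. Double deprotonation with LiN(iPr)2 (2.2 equiv, THF–DMPU, −78 °C) then ionises the acetate CH2 first and the remaining methyl group second. One equivalent of 1-iodobutane 2 is taken up at the last-formed, less stabilised carbanion. The fallback comes back to the route at 7 and replaces steps 1 and 2.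

**Step 4.**
- Hydrolysis may be slow, because the bis-phenoxide deactivates the ester carbonyl, which is also flanked on both sides.
- If the reaction is forced, or if acidification is not kept cold, CO2 is lost from the electron-rich β-resorcylic acid.

Fallback: the benzyl ester is installed before ring B exists, so no hindered ester ever has to be cleaved by base. It sets out from 4. LiN(SiMe3)2 (2.2 equiv) and dibenzyl carbonate give benzyl 2-(4-oxo-6-pentyl-4H-pyran-2-yl)acetate F4. The ring transformation is then run with the matching alkoxide, Mg(OBn)2 (from MgBu2 and benzyl alcohol), in benzyl alcohol–THF at 80 °C. It proceeds through benzyl 7-(benzyloxy)-3,5-dioxododec-6-enoate F5, which closes as in step 3. The fallback comes back to the route at 12 and makes steps 2 to 5 unnecessary.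

Further compounds
F1 | step 3 | undecane-2,4,6-trione | CCCCCC(=O)CC(=O)CC(C)=O
F2 | step 3 | 3,5,7-trioxododecanoic acid | CCCCCC(=O)CC(=O)CC(=O)CC(=O)O
F3 | step 2 | methyl 2-(6-methyl-4-oxo-4H-pyran-2-yl)acetate | Cc1cc(=O)cc(CC(=O)OC)o1
F4 | step 4 | benzyl 2-(4-oxo-6-pentyl-4H-pyran-2-yl)acetate | CCCCCc1cc(=O)cc(CC(=O)OCc2ccccc2)o1
F5 | step 4 | benzyl 7-(benzyloxy)-3,5-dioxododec-6-enoate | CCCCCC(OCc1ccccc1)=CC(=O)CC(=O)CC(=O)OCc1ccccc1
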